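## Retrosynthetic overview
1. 9 ⇒ 8: the 1,6-oxirane (last ring) comes from C2-OH-directed epoxidation of the C1=C6 bond of a trans-dihydrodiol-type dienol.
2. 8 ⇒ 7: C4=C5 comes from reductive removal of a temporary 4,5-epoxide (vinyl epoxide → diene).
3. 7 ⇒ 5: the key C2–O bond comes from a singlet-oxygen ene photooxygenation. It also moves C1=C2 to C1=C6, and the face is dictated by C3-OBz and the 4,5-epoxide.
4. 5 ⇒ 1: (−)-shikimic acid is esterified, closed to the 4,5-epoxide by Mitsunobu reaction (only C3-OH stays free), reduced with DIBAL-H and benzoylated twice.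
5. Ring order: the carbocycle is bought with 1; the temporary 4,5-oxirane forms in step 2 and is erased in step 6; the final 1,6-oxirane forms in step 7.

Assumption: ring atoms are numbered as in the target (C1 = quaternary epoxide carbon, C2 = CHOH, C3 = CHOBz, C4=C5, C6 = epoxide CH). This numbering coincides with shikimate numbering in every intermediate.

## Route

Step 1
Reactants: 1 (−)-shikimic acid
Product: 2 methyl (−)-shikimate
Conditions: MeOH, Amberlyst-15 (H+), reflux
Reagents that add atoms: methanol, CO
Why: Fischer esterification over a solid acid touches only the carboxyl group, so C3, C4 and C5 are carried over unchanged.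

Step 2
Reactants: 2 methyl (−)-shikimate
Product: 3 methyl (1S,5R,6R)-5-hydroxy-7-oxabicyclo[4.1.0]hept-3-ene-3-carboxylate (4,5-epoxide cis to the C3-OH)
Conditions: PPh3, DIAD, THF, 0 °C → rt
Reagents that add atoms: none
Why: In this Mitsunobu cyclodehydration the unhindered equatorial C5-OH is activated as the oxyphosphonium salt and displaced with inversion by the trans C4-O (the cis C3/C4 pair cannot close), which gives only the 4,5-epoxide on the face of C3-OH and leaves C3-OH as the single free hydroxyl.

Step 3
Reactants: 3 epoxy alcohol ester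
Product: 4 (1R,2R,6S)-4-(hydroxymethyl)-7-oxabicyclo[4.1.0]hept-3-en-2-ol (epoxy diol)
Conditions: DIBAL-H (3.5 equiv), CH2Cl2, −78 °C; aq. Rochelle salt
Reagents that add atoms: none
Why: DIBAL-H 1,2-reduction of the enoate at −78 °C is much faster than hydride opening of the epoxide, and no stereocentre is touched.

Step 4
Reactants: 4 epoxy diol
Product: 5 [(1S,5R,6S)-5-(benzoyloxy)-7-oxabicyclo[4.1.0]hept-3-en-3-yl]methyl benzoate (epoxy dibenzoate)
Conditions: BzCl (2.5 equiv), pyridine, DMAP (cat.), CH2Cl2, 0 °C → rt
Reagents that add atoms: benzoyl chloride, O=C(Cl)c1ccccc1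
Why: DMAP-catalysed O-acylation installs both benzoates of the target at once with retention at C3, and the C3 ester lies cis to the epoxide oxygen, so it cannot open the epoxide from the rear.

Step 5
Reactants: 5 epoxy dibenzoate
Product: 7 [(1S,4S,5R,6S)-5-(benzoyloxy)-4-hydroxy-7-oxabicyclo[4.1.0]hept-2-en-3-yl]methyl benzoate (C2-OH, C1=C6, 4,5-epoxide), via allylic hydroperoxide 6 (not isolated)
Conditions: O2 (1 atm), tetrakis(pentafluorophenyl)porphyrin (0.5 mol %), white LED, C6F6, 10 °C; then PPh3 (1.1 equiv)
Reagents that add atoms: dioxygen, O=O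
Why: Proposed new method: this is a Schenck ene photooxygenation of a shikimate-type alkene bearing two allylic benzoyloxy groups and a homoallylic epoxide, a doubly deactivated substrate class on which the reaction has not been shown (hence the long 1O2 lifetime of C6F6 and the bleach-resistant fluorinated sensitiser); 1O2 can reach only the face opposite C3-OBz and the 4,5-epoxide, the perepoxide-like transition state takes the near-perpendicular C6-H on that face because the C–H bonds alpha to the benzoyloxy groups (C3-H, CH2OBz) are electronically and conformationally switched off and C6-H is geminal to the large CH2OBz group (geminal/large-group and cis effects), so the C2–O bond forms trans to C3-OBz (C2 set by substrate control) while the alkene moves to C1=C6, and PPh3 then reduces the O–O bond with retention; the closest known reaction type is the Schenck ene reaction of trisubstituted allylic acetates followed by phosphine reduction.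

Step 6
Reactants: 7 vinyl-epoxide alcohol
Product: 8 [(5S,6S)-5-(benzoyloxy)-6-hydroxycyclohexa-1,3-dien-1-yl]methyl benzoate (dienol)
Conditions: Cp2TiCl2 (3 equiv), Mn dust, THF, rt; then add 7, 0 °C → rt; pH 7 buffer
Reagents that add atoms: none
Why: In this Nugent–RajanBabu titanocene(III) epoxide deoxygenation, Ti(III) cleaves the allylic C5–O bond by single-electron transfer, a second Ti(III) captures the allyl radical, and the β-titanoxy organotitanium collapses to C4=C5, with the benzoates, the free OH and C2/C3 untouched (the C4/C5 centres are erased on purpose).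

Step 7
Reactants: 8 dienol
Product: 9 (−)-pipoxide
Conditions: VO(acac)2 (3 mol %), t-BuOOH (decane, 1.2 equiv), CH2Cl2, 0 °C
Reagents that add atoms: tert-butyl hydroperoxide, CC(C)(C)OO
Why: In this Sharpless–Michaelson vanadium/TBHP hydroxyl-directed epoxidation the C2 vanadate ester delivers oxygen only to the adjacent allylic C1=C6 bond and only from the face of C2-OH, which sets C1 (R) and C6 (S) cis to C2-OH and leaves the remote, benzoate-deactivated C4=C5 bond alone.

## Compound list
1 | (−)-shikimic acid, (3R,4S,5R)-3,4,5-trihydroxycyclohex-1-ene-1-carboxylic acid | OC(=O)C1=C[C@@H](O)[C@@H](O)[C@H](O)C1 | starting material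
2 | methyl (−)-shikimate | COC(=O)C1=C[C@@H](O)[C@@H](O)[C@H](O)C1 | intermediate
3 | methyl (1S,5R,6R)-5-hydroxy-7-oxabicyclo[4.1.0]hept-3-ene-3-carboxylate | COC(=O)C1=C[C@@H](O)[C@H]2O[C@H]2C1 | intermediate
4 | (1R,2R,6S)-4-(hydroxymethyl)-7-oxabicyclo[4.1.0]hept-3-en-2-ol | OCC1=C[C@@H](O)[C@H]2O[C@H]2C1 | intermediate
5 | [(1S,5R,6S)-5-(benzoyloxy)-7-oxabicyclo[4.1.0]hept-3-en-3-yl]methyl benzoate | O=C(OCC1=C[C@@H](OC(=O)c2ccccc2)[C@H]2O[C@H]2C1)c1ccccc1 | intermediate
6 | [(1S,4S,5S,6S)-5-(benzoyloxy)-4-hydroperoxy-7-oxabicyclo[4.1.0]hept-2-en-3-yl]methyl benzoate | O=C(OCC1=C[C@@H]2O[C@@H]2[C@H](OC(=O)c2ccccc2)[C@H]1OO)c1ccccc1 | intermediate (not isolated)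
7 | [(1S,4S,5R,6S)-5-(benzoyloxy)-4-hydroxy-7-oxabicyclo[4.1.0]hept-2-en-3-yl]methyl benzoate | O=C(OCC1=C[C@@H]2O[C@@H]2[C@H](OC(=O)c2ccccc2)[C@H]1O)c1ccccc1 | intermediate
8 | [(5S,6S)-5-(benzoyloxy)-6-hydroxycyclohexa-1,3-dien-1-yl]methyl benzoate | O=C(OCC1=CC=C[C@H](OC(=O)c2ccccc2)[C@H]1O)c1ccccc1 | intermediate
9 | (−)-pipoxide, [(1R,2R,3S,6S)-3-(benzoyloxy)-2-hydroxy-7-oxabicyclo[4.1.0]hept-4-en-1-yl]methyl benzoate | O=C(OC[C@]12O[C@H]1C=C[C@H](OC(=O)c1ccccc1)[C@H]2O)c1ccccc1 | target

## Totals
Total steps: 7. Longest linear sequence: 7 (1 → 9).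

Stereocentres:
- C3 is bought with 1.
- C2 is set in step 5 by C3-OBz and the shikimate-derived epoxide.
- C1 and C6 are set in step 7 by C2-OH.

## Three steps most likely to fail

**Step 5 (the proposed new step).**
- Risk: the alkene is slowed by two allylic benzoyloxy groups. Some oxygen may also end up at C1, giving a tertiary hydroperoxide and an enol benzoate.
- Fallback (known chemistry, from 5 back to 7): Upjohn dihydroxylation (OsO4 cat., NMO, acetone/H2O) attacks the open face and gives the C1,C2-cis-diol F1.
- TESCl/imidazole then silylates only the secondary C2-OH, giving the mono-silyl ether F2.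
- Burgess reagent (toluene, 50 °C) removes the tertiary C1-OH by syn elimination towards C6. C2-H lies anti to the leaving group and cannot take part. This gives the allylic silyl ether F3.
- TBAF/AcOH (THF, 0 °C) frees the C2-OH and returns to 7.

**Step 6.**
- Risk: the allyl-titanium species could expel the primary benzoate or be protonated by the free OH. Ti(IV) could also promote aromatisation of 8 or bridging of C2-OH onto C5.
- Fallback (from 7 back to 8): an ionic chalcogen exchange replaces the radical reduction.
- Ph3P=Se with TFA (CH2Cl2, 0 °C) opens the epoxide at the allylic C5, passes the oxygen to phosphorus and closes to the 4,5-episelenide F4. This loses selenium spontaneously and gives 8.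

**Step 7.**
- Risk: V(V)/TBHP may oxidise the C2 carbinol to a dienone that tautomerises to a phenol. The Lewis acid may also open the vinyl epoxide of 9.
- Fallback (from 8 back to 9): singlet-oxygen [4+2] cycloaddition (O2, tetraphenylporphyrin, hν, CH2Cl2, −20 °C) occurs on the face carrying the small, hydrogen-bonding C2-OH and opposite the C3-OBz. It gives the 1,4-endoperoxide F5.
- P(OMe)3 attacks the less hindered oxygen on C4. The C1 alkoxide then closes on C6 in an SN2′ manner with loss of phosphate and gives 9.

## Further compounds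
F1 | step 5 | C1,C2-cis-diol of 5 (both OH on the face opposite C3-OBz and the 4,5-epoxide) | O=C(OC[C@]1(O)C[C@@H]2O[C@@H]2[C@H](OC(=O)c2ccccc2)[C@H]1O)c1ccccc1
F2 | step 5 | C2-O-triethylsilyl ether of F1 (tertiary C1-OH free) | O=C(OC[C@]1(O)C[C@@H]2O[C@@H]2[C@H](OC(=O)c2ccccc2)[C@H]1O[Si](CC)(CC)CC)c1ccccc1
F3 | step 5 | C2-O-triethylsilyl ether of 7 | O=C(OCC1=C[C@@H]2O[C@@H]2[C@H](OC(=O)c2ccccc2)[C@H]1O[Si](CC)(CC)CC)c1ccccc1
F4 | step 6 | 4,5-episelenide of 8 (Se on the face opposite the former epoxide oxygen) | O=C(OCC1=C[C@H]2[Se][C@H]2[C@H](OC(=O)c2ccccc2)[C@H]1O)c1ccccc1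
F5 | step 7 | 1,4-endoperoxide of 8 (2,3-dioxabicyclo[2.2.2]oct-5-ene, O–O bridge on the face of C2-OH) | O=C(OC[C@]12OO[C@H](C=C1)[C@H](OC(=O)c1ccccc1)[C@H]2O)c1ccccc1
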